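A leftover started me. Averaged over the autumn readings, ring 21.5%, isomer of the product 48.2% and open dimer 23.7%, with the substrate readings also taken off, leave 6.02% of the charge unread.

| flask | substrate | remark | time |
|---|---|---|---|
| autumn | 0.034 M | run made earlier |  |
| dusk | 0.075 M | run made earlier |  |
| flask | 0.050 M |  | 15 d |

| run | time / d | substrate / % | ring / % | isomer of the product / % | open dimer / % |
|---|---|---|---|---|---|
| autumn | 4.00 | 2.0 | 22.0 | 48.4 | 23.7 |
| autumn | 8.00 | 0 | 21.2 | 48.6 | 21.8 |
| autumn | 10.0 | 0.6 | 22.1 | 49.7 | 24.1 |
| autumn | 15.0 | 0 | 22.3 | 46.7 | 24.0 |
| autumn | 20.0 | 0.2 | 19.8 | 47.8 | 24.9 |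
| dusk | 4.00 | 0 | 17.7 | 37.3 | 38.3 |
| dusk | 8.00 | 0 | 13.3 | 35.4 | 38.6 |
| dusk | 10.0 | 0 | 15.0 | 35.0 | 37.3 |
| dusk | 15.0 | 0 | 14.8 | 37.1 | 36.8 |
| dusk | 20.0 | 1.5 | 17.3 | 35.7 | 37.4 |

(scatter of a reading: 1 percentage point)

- in percentages every species weighs as the substrate in it: one open dimer counts as two
- the analysis behind the earlier runs scatters by 1 percentage point, standard deviation
- the reaction counts as stopped when no species that holds the substrate changes by six tenths of a point or more over the second half of the time

- at 15 d, what has stopped the reaction, if anything has (all of the substrate has reacted / forward and back rates have come level / it is still moving)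
- part of the substrate gone at 15 d
- the ring standing at 15 d, as a percentage of the substrate charged
- the isomer of the product standing at 15 d, as a percentage of the substrate charged
- the open dimer standing at 15 d, as a percentage of the substrate charged
- amount of ring if the flask were left three thousand times as long, in percent of the substrate charged

In the dusk run, with its larger charge, the unread part, reckoned the same way, reads 10.3%, more than in the autumn run, so I booked it with the open dimer, on a route whose rate goes with the square of c(substrate). Ring and isomer of the product I booked on a first-order route.

I reasoned on rates. Let the second route run at c(substrate) divided by a constant, the even charge, times the first. When the substrate has fallen to half, the first rate has fallen to half and the second to a quarter, so their ratio halves. Summed over the run, the first-order share, a selectivity, is ln(1+x)/x, where x is the starting ratio.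

At x = 1 that share is 69.3%, and the autumn run reads 69.7%, so I took the even charge as 0.0342 M. For the dusk run this predicts 52.9%, against a reading of 51.7%.

For the flask, x is 1.46, so the share is 61.6%. With the autumn proportions I committed to ring 19.0%, isomer of the product 42.6% and open dimer 30.0%. I expected the substrate in the flask to be gone, as it reads 0% at 8.00 d in the autumn run, and the ring then to stay flat, as its autumn readings do within their scatter of 1 percentage point.

The forecast, a little apart from my figures, said all of the substrate has reacted, 100% gone, ring 18.7%, isomer of the product 42.5%, open dimer 30.3% and 18.7% of ring in the long run, since “the reaction stopped because the substrate ran out”.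

The flask gives, at 15 d: all of the substrate has reacted, with 100% gone, ring 18.7%, isomer of the product 43.1%, open dimer 30.2%, and ring 18.7% in the long run.

    substrate + ring → side product (k = 0.0250 M⁻¹ min⁻¹)
    substrate → ring (k = 0.00510 min⁻¹)
    2 substrate → open dimer (k = 0.0520 M⁻¹ min⁻¹)
    ring ⇌ isomer of the product (K = 2.30, k = 0.00190 min⁻¹)

The side product, which I had not read, stands at 8.01% in this flask at 15.0 d, and my even charge books it together with the open dimer. In this flask ring and isomer of the product together stand at 61.8%, against my share of 61.6%. The neighbouring flask charged with 0.12 M of substrate has x = 3.51, so the same reckoning gives a share of 42.9%. That flask stands at ring 12.9% and isomer of the product 29.6%, together 42.5%, and its open dimer stands at 47.7%.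

(The earlier runs and the new flask stem from a simulated flask from invented constants; scatter was added.)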